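The constant you need for the next charge is a turnover frequency: the L consumed per second per G charged, read from the two earlier runs below.

| flask | L | G | temperature | remark | time |
|---|---|---|---|---|---|
| oak | 1.5 M | 1.3 mol% (in portions, 3) | −5 °C | run made earlier; portions every 1.0 s |  |
| maple | 1.5 M | 3.1 mol% (in portions, 3) | 15 °C | run made earlier; portions every 1.0 s |  |
| north-east | 1.5 M | 1.5 mol% (in portions, 3) |  | at 0 °C throughout; the portions of G follow each other after 1.0 s, the first at the start | 2.0 min |
| south-east | 1.5 M | 5.1 mol% (in portions, 3) |  | at 0 °C until 1.5 min, from then on at 30 °C; the portions of G follow each other after 1.0 s, the first at the start | 3.0 min |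

- oak (time / s: Z / %, L / %): 25.0: 21, 86; 50.0: 31, 68; 60.0: 38, 65; 90.0: 56, 42
- maple (time / s: Z / %, L / %): 10.0: 79, 20; 20.0: 95, 0; 40.0: 102, 0

(standard deviation of a reading: 2 percentage points)

* the flask that ends with the higher amount of Z, in percent of the L charged, or "neither" when 2 percentage points or less lies between them (north-east / south-east / neither)
* final Z, as a percentage of the L charged, in north-east
* final Z, as a percentage of the L charged, in south-east

- what is said of Z includes Q
- Q is a solid; its amount is given per volume of the solution
- steps that have been proposed: L + G -> D; D -> J; J -> G + Z; Q <-> Z

The decision is whether the next run takes the small loading of north-east or pays for the G of south-east. Oak loses 44 percentage points of L between 25.0 s and 90.0 s, so its turnover frequency reads 0.521 s⁻¹ at −5 °C. Maple has consumed 80.0% by 10.0 s, which reads 2.58 s⁻¹ at 15 °C. Since 0 °C lies a quarter of the way from oak to maple, I take that share of the logarithmic step and get 0.777 s⁻¹.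

Now write the balance of G, the catalyst: in the proposed steps L + G -> D takes it up and J -> G + Z returns it, so cG + cD + cJ equals the G added so far, and the whole charge once the last portion is in. To clear L, each G charged must make one over the loading in turnovers, so my reckoning for north-east is 85.8 s. This is the clearing time, one over loading times turnover frequency, the time L takes if the straight fall lasts to the end. My reckoning for south-east is 25.2 s, which is shorter than the 1.5 min before its heating.

I expect the line to bend at low cL: the proposed first step, L + G -> D, goes with cL. North-east has 1.40 clearing times to spend and south-east 3.57 before the heat, so I would charge south-east's G and expect it to end ahead, beyond the margin of 2 points. The forecast differs: it gives 99% for north-east, 100% for south-east, hence neither, while naming “a slow tail in north-east” as a risk.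

The flask gives 95.4% in north-east and 100% in south-east, so south-east ends higher. The steps and their constants are these.

    L + G → D (k = 2.00 M⁻¹ s⁻¹, Ea = 56.0 kJ mol⁻¹)
    D → J (k = 2.60 s⁻¹, Ea = 68.0 kJ mol⁻¹)
    J → G + Z (k = 2.50 s⁻¹, Ea = 63.0 kJ mol⁻¹)
    Q ⇌ Z, rate k4*(cs4 - [Z]) while solid is left; crystals form when [Z] > cs4 (solubility = 0.380 M, k = 2.00 s⁻¹)
    (constants at 0 °C)

North-east passed its reckoned clearing time of 85.8 s and still held L 4.47% of the L charged at 2.00 min, with D 4.72% and J 4.98% of the catalyst charged. The same flask with 0.38 mol% of G reckons to a clearing time of 339 s, so the straight line spends 35.4% of its L in 2.0 min. That flask ends with Z 37.5% and L 62.3%.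

The runs are simulated with constants of no real substance, and the scatter is random.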